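**Retrosynthetic overview**
1. The target comes from global O-demethylation of its hexamethyl ether.
2. The C6–C6'' biaryl bond is made late by Suzuki–Miyaura union of two complete (2S)-flavanone halves, a 6-bromo half and a 6-pinacolboryl half.
3. Each half comes from a rhodium-catalysed enantioselective 1,4-addition of (4-methoxyphenyl)boronic acid (ring B, from 4-bromophenol) to a 6-substituted 5,7-dimethoxychromone; this sets C2.
4. Both chromones come from one 3-bromo-6-hydroxy-2,4-dimethoxyacetophenone (Br kept, or exchanged for Bpin), made from 4-bromo-3,5-dimethoxyphenol and ultimately resorcinol.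
5. Ring order: ring A is functionalised first, ring C is closed onto it, ring B is added last in each half, then the halves are joined.

Assumption: the target SMILES fixes only C2 and C2'' (both S); the biaryl axis is undefined there and is taken as formed.
Assumption: the (S)-bisphosphine is taken to give the 2S adduct (same facial sense as (S)-BINAP with cyclohexenone); if the sense is opposite, the (R)-ligand is used and nothing else changes.

**Route**

Step 1
Reactants: 1 resorcinol
Product: 2 1,3-dimethoxybenzene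
Conditions: MeI (2.5 equiv), K2CO3, acetone, reflux
Reagents that add atoms: iodomethane CI
Why: Williamson ether synthesis gives two robust methyl ethers that also act as ortho-directing groups for the next step.

Step 2
Reactants: 2 1,3-dimethoxybenzene
Product: 4 2-bromo-1,3-dimethoxybenzene, via aryllithium 3 (not isolated)
Conditions: n-BuLi, THF, 0 °C → rt; then BrCH2CH2Br, −78 °C → rt
Reagents that add atoms: 1,2-dibromoethane BrCCBr; n-butyllithium [Li]CCCC (lithium of 3 only)
Why: Directed ortho-metalation removes only the C2–H between the two methoxy groups, and bromine transfer from 1,2-dibromoethane puts the halogen unambiguously on the future C6.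

Step 3
Reactants: 4 2-bromo-1,3-dimethoxybenzene
Product: 6 4-bromo-3,5-dimethoxyphenol, via arylboronic ester 5 (not isolated)
Conditions: [Ir(OMe)(cod)]2 (1.5 mol %), 4,4'-di-tert-butyl-2,2'-bipyridine (3 mol %), B2pin2 (0.6 equiv), THF, 80 °C; then KHSO5 (as 2KHSO5·KHSO4·K2SO4), acetone/H2O, rt
Reagents that add atoms: bis(pinacolato)diboron CC1(C)OB(OC1(C)C)B1OC(C)(C)C(C)(C)O1 (boron of 5 only); potassium peroxymonosulfate [K+].[O-]S(=O)(=O)OO
Why: Sterically controlled iridium-catalysed C–H borylation reacts only at C5–H (the one C–H without an ortho substituent; aryl bromide tolerated), and oxidation of the C–B bond gives the phenol at that position.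

Step 4
Reactants: 6 4-bromo-3,5-dimethoxyphenol
Product: 8 1-(3-bromo-6-hydroxy-2,4-dimethoxyphenyl)ethan-1-one, via aryl acetate 7 (not isolated)
Conditions: AcCl (1.2 equiv), Sc(OTf)3 (10 mol %), toluene/MeNO2 (7:1), 100 °C
Reagents that add atoms: acetyl chloride CC(Cl)=O
Why: O-acetylation followed by Lewis-acid-catalysed Fries rearrangement; the para position is blocked by Br and the two ortho positions are equivalent, so only this hydrogen-bonded ortho-hydroxy ketone can form, with the free OH on the side remote from Br.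

Step 5
Reactants: 8 1-(3-bromo-6-hydroxy-2,4-dimethoxyphenyl)ethan-1-one
Product: 9 (E)-1-(3-bromo-6-hydroxy-2,4-dimethoxyphenyl)-3-(dimethylamino)prop-2-en-1-one
Conditions: Me2NCH(OMe)2 (2 equiv), toluene, 95 °C
Reagents that add atoms: N,N-dimethylformamide dimethyl acetal COC(OC)N(C)C
Why: Condensation of the methyl ketone with the amide acetal gives the (E)-enaminone, which carries the future C2.

Step 6
Reactants: 9 (E)-enaminone
Product: 10 6-bromo-5,7-dimethoxy-4H-chromen-4-one
Conditions: conc. HCl, CH2Cl2, 40 °C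
Reagents that add atoms: none
Why: Acid-promoted intramolecular oxa-Michael addition of the single free phenol and loss of dimethylamine closes ring C; because that OH is the one remote from Br, the bromine ends at C6.

Step 7
Reactants: 11 4-bromophenol
Product: 12 1-bromo-4-methoxybenzene
Conditions: MeI (1.3 equiv), K2CO3, acetone, reflux
Reagents that add atoms: iodomethane CI
Why: Williamson ether synthesis protects the ring B phenol with the same group as ring A.

Step 8
Reactants: 12 1-bromo-4-methoxybenzene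
Product: 15 (4-methoxyphenyl)boronic acid, via aryllithium 13 (not isolated), via lithium aryl(triisopropoxy)borate 14 (not isolated)
Conditions: n-BuLi, THF, −78 °C; B(OiPr)3, −78 °C → rt; then 1 M HCl
Reagents that add atoms: triisopropyl borate CC(C)OB(OC(C)C)OC(C)C; water O; n-butyllithium [Li]CCCC (lithium of 13 and 14 only)
Why: Bromine–lithium exchange, trapping as the borate and hydrolysis is the standard boronic acid synthesis.

Step 9
Reactants: 10 6-bromo-5,7-dimethoxy-4H-chromen-4-one; 15 (4-methoxyphenyl)boronic acid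
Product: 16 (2S)-6-bromo-5,7-dimethoxy-2-(4-methoxyphenyl)chroman-4-one
Conditions: [Rh(OH)(cod)]2 (1.5 mol %), (S)-MeO-F12-BIPHEP [(S)-2,2'-bis(bis(3,4,5-trifluorophenyl)phosphino)-6,6'-dimethoxybiphenyl] (3.3 mol %), 15 (3 equiv), toluene/H2O (20:1), 40 °C
Reagents that add atoms: none
Why: Hayashi–Miyaura asymmetric 1,4-addition: the aryl–rhodium species adds to C2 on the enone face left open by the electron-poor (S)-bisphosphine, setting C2 as S; the aryl bromide is inert to monovalent rhodium and no base is present to reopen the ring.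

Step 10
Reactants: 8 1-(3-bromo-6-hydroxy-2,4-dimethoxyphenyl)ethan-1-one
Product: 17 1-[6-hydroxy-2,4-dimethoxy-3-(4,4,5,5-tetramethyl-1,3,2-dioxaborolan-2-yl)phenyl]ethan-1-one
Conditions: Pd2(dba)3 (2 mol %), XPhos (8 mol %), B2pin2 (1.5 equiv), KOAc (3 equiv), 1,4-dioxane, 100 °C
Reagents that add atoms: bis(pinacolato)diboron CC1(C)OB(OC1(C)C)B1OC(C)(C)C(C)(C)O1
Why: Miyaura borylation with a bulky dialkylbiarylphosphine handles the di-ortho-substituted bromide; it is done on the acetophenone, before the pyranone and the stereocentre exist, so it can be forced without risk to either.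

Step 11
Reactants: 17 boryl acetophenone
Product: 19 5,7-dimethoxy-6-(4,4,5,5-tetramethyl-1,3,2-dioxaborolan-2-yl)-4H-chromen-4-one, via boryl enaminone 18 (not isolated)
Conditions: Me2NCH(OMe)2 (2 equiv), toluene, 95 °C; evaporate; TsOH·H2O (1.1 equiv), CH2Cl2, rt
Reagents that add atoms: N,N-dimethylformamide dimethyl acetal COC(OC)N(C)C
Why: Same enaminone condensation and cyclisation as steps 5 and 6, telescoped so the boryl enaminone is not chromatographed and closed with a mild anhydrous acid to avoid protodeboronation.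

Step 12
Reactants: 19 6-boryl-5,7-dimethoxychromone; 15 (4-methoxyphenyl)boronic acid
Product: 20 (2S)-5,7-dimethoxy-2-(4-methoxyphenyl)-6-(4,4,5,5-tetramethyl-1,3,2-dioxaborolan-2-yl)chroman-4-one
Conditions: [Rh(OH)(cod)]2 (1.5 mol %), (S)-MeO-F12-BIPHEP (3.3 mol %), 15 (3 equiv), toluene/H2O (20:1), 40 °C
Reagents that add atoms: none
Why: Same asymmetric 1,4-addition as step 9, setting C2 as S; the unhindered boronic acid transmetalates far faster than the di-ortho-substituted pinacol boronate of the substrate, which is carried through.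

Step 13
Reactants: 16 (2S)-6-bromoflavanone half; 20 (2S)-6-borylflavanone half
Product: 21 (2S,2'S)-5,5',7,7'-tetramethoxy-2,2'-bis(4-methoxyphenyl)-2,2',3,3'-tetrahydro-4H,4'H-[6,6'-bichromene]-4,4'-dione
Conditions: Pd(OAc)2 (5 mol %), SPhos (10 mol %), K3PO4·H2O (3 equiv), toluene, 90 °C
Reagents that add atoms: none
Why: Suzuki–Miyaura coupling with a dialkylbiarylphosphine, a ligand class suited to tetra-ortho-alkoxy biaryls; the weak, largely insoluble base in toluene limits enolisation and retro-oxa-Michael opening, so both C2 centres are retained.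

Step 14
Reactants: 21 hexamethyl ether
Product: 22 succedaneaflavanone, (2S,2'S)-5,5',7,7'-tetrahydroxy-2,2'-bis(4-hydroxyphenyl)-2,2',3,3'-tetrahydro-4H,4'H-[6,6'-bichromene]-4,4'-dione
Conditions: BBr3 (15 equiv), CH2Cl2, −78 → 0 °C; then H2O
Reagents that add atoms: none
Why: Lewis-acid ether cleavage (bromide attacks the O-methyl of each boron-complexed ether); the low temperature and complexation of the ring B oxygen disfavour ionisation of the C2–O bond, so the 2S centres are kept.

**Compound list**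
1 | resorcinol | Oc1cccc(O)c1 | starting material
2 | 1,3-dimethoxybenzene | COc1cccc(OC)c1 | intermediate
3 | (2,6-dimethoxyphenyl)lithium | [Li]c1c(OC)cccc1OC | intermediate (not isolated)
4 | 2-bromo-1,3-dimethoxybenzene | COc1cccc(OC)c1Br | intermediate
5 | 2-(4-bromo-3,5-dimethoxyphenyl)-4,4,5,5-tetramethyl-1,3,2-dioxaborolane | COc1cc(B2OC(C)(C)C(C)(C)O2)cc(OC)c1Br | intermediate (not isolated)
6 | 4-bromo-3,5-dimethoxyphenol | COc1cc(O)cc(OC)c1Br | intermediate
7 | 4-bromo-3,5-dimethoxyphenyl acetate | CC(=O)Oc1cc(OC)c(Br)c(OC)c1 | intermediate (not isolated)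
8 | 1-(3-bromo-6-hydroxy-2,4-dimethoxyphenyl)ethan-1-one | CC(=O)c1c(O)cc(OC)c(Br)c1OC | intermediate
9 | (E)-1-(3-bromo-6-hydroxy-2,4-dimethoxyphenyl)-3-(dimethylamino)prop-2-en-1-one | CN(C)/C=C/C(=O)c1c(O)cc(OC)c(Br)c1OC | intermediate
10 | 6-bromo-5,7-dimethoxy-4H-chromen-4-one | COc1cc2occc(=O)c2c(OC)c1Br | intermediate
11 | 4-bromophenol | Oc1ccc(Br)cc1 | starting material
12 | 1-bromo-4-methoxybenzene | COc1ccc(Br)cc1 | intermediate
13 | (4-methoxyphenyl)lithium | [Li]c1ccc(OC)cc1 | intermediate (not isolated)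
14 | lithium triisopropoxy(4-methoxyphenyl)borate | [Li+].COc1ccc(cc1)[B-](OC(C)C)(OC(C)C)OC(C)C | intermediate (not isolated)
15 | (4-methoxyphenyl)boronic acid | COc1ccc(cc1)B(O)O | intermediate
16 | (2S)-6-bromo-5,7-dimethoxy-2-(4-methoxyphenyl)chroman-4-one | O=C1C[C@@H](c2ccc(OC)cc2)Oc2cc(OC)c(Br)c(OC)c21 | intermediate
17 | 1-[6-hydroxy-2,4-dimethoxy-3-(4,4,5,5-tetramethyl-1,3,2-dioxaborolan-2-yl)phenyl]ethan-1-one | CC(=O)c1c(O)cc(OC)c(B2OC(C)(C)C(C)(C)O2)c1OC | intermediate
18 | (E)-3-(dimethylamino)-1-[6-hydroxy-2,4-dimethoxy-3-(4,4,5,5-tetramethyl-1,3,2-dioxaborolan-2-yl)phenyl]prop-2-en-1-one | CN(C)/C=C/C(=O)c1c(O)cc(OC)c(B2OC(C)(C)C(C)(C)O2)c1OC | intermediate (not isolated)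
19 | 5,7-dimethoxy-6-(4,4,5,5-tetramethyl-1,3,2-dioxaborolan-2-yl)-4H-chromen-4-one | COc1cc2occc(=O)c2c(OC)c1B1OC(C)(C)C(C)(C)O1 | intermediate
20 | (2S)-5,7-dimethoxy-2-(4-methoxyphenyl)-6-(4,4,5,5-tetramethyl-1,3,2-dioxaborolan-2-yl)chroman-4-one | O=C1C[C@@H](c2ccc(OC)cc2)Oc2cc(OC)c(B3OC(C)(C)C(C)(C)O3)c(OC)c21 | intermediate
21 | (2S,2'S)-5,5',7,7'-tetramethoxy-2,2'-bis(4-methoxyphenyl)-2,2',3,3'-tetrahydro-4H,4'H-[6,6'-bichromene]-4,4'-dione | O=C1C[C@@H](c2ccc(OC)cc2)Oc2cc(OC)c(-c3c(OC)cc4c(c3OC)C(=O)C[C@@H](c3ccc(OC)cc3)O4)c(OC)c21 | intermediate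
22 | succedaneaflavanone | O=C1C[C@@H](c2ccc(O)cc2)Oc2cc(O)c(-c3c(O)cc4c(c3O)C(=O)C[C@@H](c3ccc(O)cc3)O4)c(O)c21 | target

**Step count**
Total step count: 14.
Longest linear sequence: 9 steps (1 → 2 → 4 → 6 → 8 → 17 → 19 → 20 → 21 → 22; the path through 9, 10 and 16 is equally long).

**Three steps most likely to fail**

Step 12. The di-ortho-alkoxy pinacol boronate of 19 may protodeboronate or transmetalate under the aqueous rhodium conditions, and its precursor step 10 is a hindered borylation. The fallback sets out from bromoflavanone 16 and comes back to the route at 20. Part of 16 is borylated directly with pinacolborane (PdCl2(MeCN)2, SPhos, HBpin, Et3N, 1,4-dioxane, 80 °C), so the C–B bond is made after ring C and the stereocentre instead of before them. This bypasses steps 10 to 12 and makes no new compound (F0).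

Step 13. A tetra-ortho-alkoxy biaryl coupling between two large halves may stall, and prolonged heating with base could erode the C2 centres by retro-oxa-Michael opening. The fallback sets out from the achiral chromones 10 and 19 and comes back at 21. They are coupled under more forcing conditions (Pd(OAc)2, SPhos, K3PO4, toluene/H2O, 110 °C) to 5,5',7,7'-tetramethoxy-4H,4'H-[6,6'-bichromene]-4,4'-dione F1. A twofold asymmetric 1,4-addition of 15 (6 equiv, [Rh(OH)(cod)]2, (S)-MeO-F12-BIPHEP, toluene/H2O, 40 °C) then sets both stereocentres after the biaryl bond exists.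

Step 14. Six methyl ethers must be cleaved by a strong Lewis acid without ionising the benzylic C2–O bond; ring opening to the chalcone or racemisation is the main danger. The fallback sets out from bromochromone 10 and 4-bromophenol 11, swaps the protecting groups before any stereocentre exists, and comes back at 22.
- BBr3 (CH2Cl2, 0 °C → rt) on 10 gives 6-bromo-5,7-dihydroxy-4H-chromen-4-one F2.
- MOMCl, NaH, DMF gives 6-bromo-5,7-bis(methoxymethoxy)-4H-chromen-4-one F3.
- Part of F3 is borylated (Pd2(dba)3, XPhos, B2pin2, KOAc, dioxane) to 5,7-bis(methoxymethoxy)-6-(4,4,5,5-tetramethyl-1,3,2-dioxaborolan-2-yl)-4H-chromen-4-one F4.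
- 11 is converted with MOMCl, i-Pr2NEt into 1-bromo-4-(methoxymethoxy)benzene F5, and then with n-BuLi, B(OiPr)3 and aqueous NH4Cl work-up into [4-(methoxymethoxy)phenyl]boronic acid F6.
- Rhodium-catalysed addition of F6 (conditions of step 9) to F3 gives (2S)-6-bromo-5,7-bis(methoxymethoxy)-2-[4-(methoxymethoxy)phenyl]chroman-4-one F7, and to F4 gives (2S)-5,7-bis(methoxymethoxy)-2-[4-(methoxymethoxy)phenyl]-6-(4,4,5,5-tetramethyl-1,3,2-dioxaborolan-2-yl)chroman-4-one F8.
- Suzuki coupling of F7 and F8 (conditions of step 13) gives (2S,2'S)-5,5',7,7'-tetrakis(methoxymethoxy)-2,2'-bis[4-(methoxymethoxy)phenyl]-2,2',3,3'-tetrahydro-4H,4'H-[6,6'-bichromene]-4,4'-dione F9.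
- 3 M HCl in MeOH at 40 °C removes the six acetals and gives 22.

**Further compounds**
F0 | step 12 | none | none
F1 | step 13 | 5,5',7,7'-tetramethoxy-4H,4'H-[6,6'-bichromene]-4,4'-dione | COc1cc2occc(=O)c2c(OC)c1-c1c(OC)cc2occc(=O)c2c1OC
F2 | step 14 | 6-bromo-5,7-dihydroxy-4H-chromen-4-one | Oc1cc2occc(=O)c2c(O)c1Br
F3 | step 14 | 6-bromo-5,7-bis(methoxymethoxy)-4H-chromen-4-one | COCOc1cc2occc(=O)c2c(OCOC)c1Br
F4 | step 14 | 5,7-bis(methoxymethoxy)-6-(4,4,5,5-tetramethyl-1,3,2-dioxaborolan-2-yl)-4H-chromen-4-one | COCOc1cc2occc(=O)c2c(OCOC)c1B1OC(C)(C)C(C)(C)O1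
F5 | step 14 | 1-bromo-4-(methoxymethoxy)benzene | COCOc1ccc(Br)cc1
F6 | step 14 | [4-(methoxymethoxy)phenyl]boronic acid | COCOc1ccc(cc1)B(O)O
F7 | step 14 | (2S)-6-bromo-5,7-bis(methoxymethoxy)-2-[4-(methoxymethoxy)phenyl]chroman-4-one | O=C1C[C@@H](c2ccc(OCOC)cc2)Oc2cc(OCOC)c(Br)c(OCOC)c21
F8 | step 14 | (2S)-5,7-bis(methoxymethoxy)-2-[4-(methoxymethoxy)phenyl]-6-(4,4,5,5-tetramethyl-1,3,2-dioxaborolan-2-yl)chroman-4-one | O=C1C[C@@H](c2ccc(OCOC)cc2)Oc2cc(OCOC)c(B3OC(C)(C)C(C)(C)O3)c(OCOC)c21
F9 | step 14 | (2S,2'S)-5,5',7,7'-tetrakis(methoxymethoxy)-2,2'-bis[4-(methoxymethoxy)phenyl]-2,2',3,3'-tetrahydro-4H,4'H-[6,6'-bichromene]-4,4'-dione | O=C1C[C@@H](c2ccc(OCOC)cc2)Oc2cc(OCOC)c(-c3c(OCOC)cc4c(c3OCOC)C(=O)C[C@@H](c3ccc(OCOC)cc3)O4)c(OCOC)c21
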